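**Plan**
- Retrosynthesis: the three aryl methyl ethers are removed, the isopropenyl group is traced back to a C3 carboxylate (C=CH2, then C–CH3), and ring B is cut at C1–C2.
- Enabling feature: in ring B the C2 methylene lies between the C1 aryl ketone and the C3 methine. Without C2 the core is an indan-1-one whose C2 carries the ester plus CH2Br and whose C3 is the quaternary carbon (C4 of the target).
- Further cuts: C2–CH2Br, C4–CH3 (conjugate methylation of an indenone), C4–C4a (Nazarov), the alkylidene C=C (Knoevenagel), the ester C–C (Claisen), aryl–acyl and aryl–isopropyl.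
- Forward: arene → aryl β-keto ester → five-membered ring (Nazarov) → indenone → quaternary centre → bromomethylation → radical one-carbon expansion to six-membered ring B → side-chain and arene unmasking.
- Stereochemistry: C4 from ligand-controlled copper-catalysed methyl addition to the planar indenone; C3 from hydrogen-atom transfer to the ring-expanded radical anti to the propanoate arm, carried through non-epimerising steps.

Key step: step 10

Remarks: tetralone numbering is used for ring B compounds (C1 ketone, C2 methylene, C3 methine, C4 quaternary carbon, C5/C6/C8 oxygens, C7 isopropyl). The target SMILES places the isopropenyl group cis to the propanoic acid arm, i.e. (3S,4R), and the route is planned for that isomer. Arene 5 is prepared, since its commercial supply is not assumed.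

**Step 1**
Reactants: 1 1,2,4-trimethoxybenzene; 2 acetone
Product: 4 2-(2,3,6-trimethoxyphenyl)propan-2-ol, via aryllithium 3 (not isolated)
Conditions: n-BuLi, TMEDA, THF, 0 °C; then 2, −78 °C → rt; H2O
Reagents that add atoms: none
Why: Directed ortho-lithiation takes place at the C–H flanked by two methoxy groups, and the aryllithium adds to acetone (1,2-addition) to give the tertiary benzylic alcohol.

**Step 2**
Reactants: 4 2-(2,3,6-trimethoxyphenyl)propan-2-ol
Product: 5 2-isopropyl-1,3,4-trimethoxybenzene
Conditions: Et3SiH, CF3CO2H, CH2Cl2, 0 °C → rt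
Reagents that add atoms: none
Why: Ionic hydrogenation, in which acid ionises the tertiary benzylic alcohol to a cation stabilised by the ortho methoxy groups and the silane transfers hydride.

**Step 3**
Reactants: 5 2-isopropyl-1,3,4-trimethoxybenzene; 6 acetyl chloride
Product: 7 1-[2,4,5-trimethoxy-3-(propan-2-yl)phenyl]ethan-1-one
Conditions: 6, SnCl4, CH2Cl2, −20 → 0 °C
Reagents that add atoms: none
Why: Friedel–Crafts acylation should go to the one free position that is ortho and para to methoxy groups (the future C8a, the site where this arene is also halogenated), and the mild Lewis acid at low temperature should spare the methoxy group next to the new ketone.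

**Step 4**
Reactants: 7 1-[2,4,5-trimethoxy-3-(propan-2-yl)phenyl]ethan-1-one; 8 dibenzyl carbonate
Product: 9 benzyl 3-oxo-3-[2,4,5-trimethoxy-3-(propan-2-yl)phenyl]propanoate
Conditions: NaH, 8, THF, reflux; aq. HCl
Reagents that add atoms: none
Why: Crossed Claisen condensation of the methyl ketone enolate with a non-enolisable carbonate, driven by irreversible deprotonation of the β-keto ester formed.

**Step 5**
Reactants: 9 benzyl 3-oxo-3-[2,4,5-trimethoxy-3-(propan-2-yl)phenyl]propanoate; 10 methyl 4-oxobutanoate
Product: 11 1-benzyl 6-methyl 2-[2,4,5-trimethoxy-3-(propan-2-yl)benzoyl]hex-2-enedioate (E/Z mixture)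
Conditions: piperidine (cat.), AcOH (cat.), 4 Å MS, benzene, rt → 60 °C
Reagents that add atoms: none
Why: Knoevenagel condensation of the active methylene with the aldehyde under piperidinium acetate catalysis with removal of water; the alkene geometry is irrelevant because both isomers converge over steps 6 and 7.

**Step 6**
Reactants: 11 1-benzyl 6-methyl 2-[2,4,5-trimethoxy-3-(propan-2-yl)benzoyl]hex-2-enedioate
Product: 12 racemic trans-benzyl 4,5,7-trimethoxy-3-(3-methoxy-3-oxopropyl)-1-oxo-6-(propan-2-yl)indane-2-carboxylate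
Conditions: Cu(OTf)2 (10 mol %), ClCH2CH2Cl, 60 °C
Reagents that add atoms: none
Why: Lewis acid-catalysed Nazarov cyclisation of a polarised aryl vinyl ketone, in which chelation of the β-keto ester gives the pentadienyl-type cation that closes 4π-conrotatory onto the aryl carbon ortho to a methoxy group (the C4–C4a bond that Nazarov closures of this trimethoxy-isopropyl arene are known to form); both stereocentres of 12 are erased in step 7.

**Step 7**
Reactants: 12 racemic trans-benzyl 4,5,7-trimethoxy-3-(3-methoxy-3-oxopropyl)-1-oxo-6-(propan-2-yl)indane-2-carboxylate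
Product: 15 benzyl 4,5,7-trimethoxy-3-(3-methoxy-3-oxopropyl)-1-oxo-6-(propan-2-yl)-1H-indene-2-carboxylate, via C2 phenylselenide 13 (not isolated), via C2 selenoxide 14 (not isolated)
Conditions: PhSeCl, pyridine, CH2Cl2, 0 °C; aq. wash; then 30% H2O2, CH2Cl2, 0 °C → rt
Reagents that add atoms: none
Why: α-Selenenylation of the enolised β-keto ester, oxidation and syn-selenoxide elimination toward the only β-hydrogen (C3–H) is the standard dehydrogenation of cyclic β-keto esters and should give the achiral indenone.

**Step 8**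
Reactants: 15 benzyl 4,5,7-trimethoxy-3-(3-methoxy-3-oxopropyl)-1-oxo-6-(propan-2-yl)-1H-indene-2-carboxylate
Product: 16 benzyl (3R)-4,5,7-trimethoxy-3-(3-methoxy-3-oxopropyl)-3-methyl-1-oxo-6-(propan-2-yl)indane-2-carboxylate (C2 epimers plus enol)
Conditions: Me2Zn, Cu(OTf)2 (5 mol %), BINOL-derived phosphoramidite of bis(1-phenylethyl)amine (10 mol %, the antipode that gives 3R), toluene, −30 → 0 °C; aq. HCl
Reagents that add atoms: dimethylzinc, C[Zn]C
Why: Copper-catalysed asymmetric conjugate addition of a dialkylzinc to a β-substituted 2-alkoxycarbonyl cyclic enone, a substrate class known to give all-carbon quaternary centres; the doubly activated planar indenone offsets the low reactivity of Me2Zn, and the chiral copper–phosphoramidite complex selects the face of C3 (the future C4).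

**Step 9**
Reactants: 16 benzyl (3R)-4,5,7-trimethoxy-3-(3-methoxy-3-oxopropyl)-3-methyl-1-oxo-6-(propan-2-yl)indane-2-carboxylate; 17 dibromomethane
Product: 18 benzyl (3S)-2-(bromomethyl)-4,5,7-trimethoxy-3-(3-methoxy-3-oxopropyl)-3-methyl-1-oxo-6-(propan-2-yl)indane-2-carboxylate (both C2 epimers; same spatial arrangement at C3 as in 16, the descriptor changes by priority only)
Conditions: NaH, 17 (excess), THF/DMPU, 0 → 45 °C
Reagents that add atoms: none
Why: C-Alkylation of the sodium enolate of the β-keto ester with excess dibromomethane in a dipolar medium is the standard entry to 2-(bromomethyl) β-keto esters; the neopentylic product does not react a second time and its C2 configuration is irrelevant.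

**Step 10**
Reactants: 18 benzyl (3S)-2-(bromomethyl)-4,5,7-trimethoxy-3-(3-methoxy-3-oxopropyl)-3-methyl-1-oxo-6-(propan-2-yl)indane-2-carboxylate
Product: 19 benzyl (3R,4R)-5,6,8-trimethoxy-4-(3-methoxy-3-oxopropyl)-4-methyl-1-oxo-7-(propan-2-yl)-1,2,3,4-tetrahydronaphthalene-3-carboxylate (tetralone numbering; ester cis to the propanoate arm)
Conditions: (Me3Si)3SiH, AIBN, benzene, 80 °C, syringe-pump addition, 5 mM
Reagents that add atoms: none
Why: Bromine abstraction by the silyl radical gives the primary radical, which adds 3-exo-trig to the adjacent indanone carbonyl; the cyclopropyloxy radical then opens by β-scission of the old carbonyl–C2 ring bond, so the carbonyl carbon is now bonded to the former bromomethyl carbon (the C1–C2 bond of ring B) and the five-membered ketone becomes the six-membered one. This is the Dowd–Beckwith ring expansion, established for 2-(bromomethyl) cyclic and benzo-fused β-keto esters. The benzyl ester secures the direction of scission, because it makes the ring-expanded tertiary C3 radical the most stabilised outlet, while its own carbonyl is a poor radical acceptor. The new C3 stereocentre is set in the final hydrogen transfer: in the flattened radical the propanoate arm on C4 should sit pseudoaxial, because the in-plane site between the C5 methoxy group and the ester suits the smaller methyl, so the bulky silane should deliver hydrogen to the opposite face and leave the ester cis to the arm, with a bias that is expected to be moderate. The step also needs rearrangement to outrun direct reduction of the primary radical, which the slow donor (Me3Si)3SiH at high dilution should secure. Both C2 epimers of 18 give the same radical.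

**Step 11**
Reactants: 19 benzyl (3R,4R)-5,6,8-trimethoxy-4-(3-methoxy-3-oxopropyl)-4-methyl-1-oxo-7-(propan-2-yl)-1,2,3,4-tetrahydronaphthalene-3-carboxylate
Product: 20 (3R,4R)-5,6,8-trimethoxy-4-(3-methoxy-3-oxopropyl)-4-methyl-1-oxo-7-(propan-2-yl)-1,2,3,4-tetrahydronaphthalene-3-carboxylic acid
Conditions: H2 (1 atm), 10% Pd/C, EtOAc, rt
Reagents that add atoms: none
Why: Hydrogenolysis of the benzyl ester is much faster than reduction of the hindered electron-rich aryl ketone and leaves the methyl ester and C3 untouched.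

**Step 12**
Reactants: 20 (3R,4R)-5,6,8-trimethoxy-4-(3-methoxy-3-oxopropyl)-4-methyl-1-oxo-7-(propan-2-yl)-1,2,3,4-tetrahydronaphthalene-3-carboxylic acid
Product: 22 methyl 3-[(3R,4R)-3-acetyl-5,6,8-trimethoxy-4-methyl-1-oxo-7-(propan-2-yl)-1,2,3,4-tetrahydronaphthalen-4-yl]propanoate, via acid chloride 21 (not isolated)
Conditions: (COCl)2, DMF (cat.), CH2Cl2, 0 °C → rt; then Me2CuLi (from MeLi, CuI), Et2O, −78 °C
Reagents that add atoms: lithium dimethylcuprate, [Li+].C[Cu-]C
Why: Ketone synthesis from an acid chloride and a lithium dialkylcuprate, which at −78 °C does not touch the aryl ketone or the methyl ester and is non-basic enough to preserve C3.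

**Step 13**
Reactants: 22 methyl 3-[(3R,4R)-3-acetyl-5,6,8-trimethoxy-4-methyl-1-oxo-7-(propan-2-yl)-1,2,3,4-tetrahydronaphthalen-4-yl]propanoate
Product: 23 methyl 3-[(3S,4R)-5,6,8-trimethoxy-4-methyl-1-oxo-7-(propan-2-yl)-3-(prop-1-en-2-yl)-1,2,3,4-tetrahydronaphthalen-4-yl]propanoate
Conditions: Ph3PCH3Br, KOtBu, THF, 0 °C; then 22, −20 → 10 °C
Reagents that add atoms: methylenetriphenylphosphorane, C=P(c1ccccc1)(c1ccccc1)c1ccccc1
Why: Wittig methylenation should be selective for the saturated methyl ketone over the conjugated aryl ketone (as in enone-containing diketones, where the saturated carbonyl reacts first), and near-stoichiometric salt-free ylide at low temperature limits epimerisation at C3.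

**Step 14**
Reactants: 23 methyl 3-[(3S,4R)-5,6,8-trimethoxy-4-methyl-1-oxo-7-(propan-2-yl)-3-(prop-1-en-2-yl)-1,2,3,4-tetrahydronaphthalen-4-yl]propanoate
Product: 24 3-[(3S,4R)-5,6,8-trimethoxy-4-methyl-1-oxo-7-(propan-2-yl)-3-(prop-1-en-2-yl)-1,2,3,4-tetrahydronaphthalen-4-yl]propanoic acid
Conditions: LiOH, THF/H2O, rt; aq. HCl
Reagents that add atoms: lithium hydroxide, [Li+].[OH-]
Why: Saponification of the unhindered primary methyl ester at a stage where C3 bears no acidifying group, done here so that the later quinone never needs prolonged base.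

**Step 15**
Reactants: 24 3-[(3S,4R)-5,6,8-trimethoxy-4-methyl-1-oxo-7-(propan-2-yl)-3-(prop-1-en-2-yl)-1,2,3,4-tetrahydronaphthalen-4-yl]propanoic acid
Product: 25 3-[(3S,4R)-6-methoxy-4-methyl-1,5,8-trioxo-7-(propan-2-yl)-3-(prop-1-en-2-yl)-1,2,3,4,5,8-hexahydronaphthalen-4-yl]propanoic acid
Conditions: (NH4)2Ce(NO3)6, MeCN/H2O, 0 °C
Reagents that add atoms: water, O
Why: Oxidative demethylation of the para-dimethoxy pair (C5/C8) through the arene radical cation and attack of water should give the 5,8-quinone, with the C6 methoxy group left as a vinylogous ester and the isolated alkene and acid untouched under brief cold conditions.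

**Step 16**
Reactants: 25 3-[(3S,4R)-6-methoxy-4-methyl-1,5,8-trioxo-7-(propan-2-yl)-3-(prop-1-en-2-yl)-1,2,3,4,5,8-hexahydronaphthalen-4-yl]propanoic acid
Product: 27 3-[(3S,4R)-5,6,8-trihydroxy-4-methyl-1-oxo-7-(propan-2-yl)-3-(prop-1-en-2-yl)-1,2,3,4-tetrahydronaphthalen-4-yl]propanoic acid (CNP0198818.2), via hydroxyquinone acid 26 (not isolated)
Conditions: NaOH (0.2 M), THF/H2O, 0 °C, Ar, short contact; aq. HCl; then Na2S2O4, EtOAc/H2O, rt
Reagents that add atoms: sodium hydroxide, [Na+].[OH-]
Why: Hydroxide displaces the methoxy group of the methoxyquinone by conjugate addition–elimination (hydrolysis of a vinylogous ester) and dithionite reduces the hydroxyquinone to the hydroxyhydroquinone; short contact with cold dilute base under argon is meant to avoid enolisation-driven internal redox isomerisation that would endanger C3.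

**Compound list**
1 | 1,2,4-trimethoxybenzene | COc1ccc(OC)c(OC)c1 | starting material
2 | acetone | CC(C)=O | starting material
3 | (2,3,6-trimethoxyphenyl)lithium | [Li]c1c(OC)ccc(OC)c1OC | intermediate (not isolated)
4 | 2-(2,3,6-trimethoxyphenyl)propan-2-ol | COc1ccc(OC)c(OC)c1C(C)(C)O | intermediate
5 | 2-isopropyl-1,3,4-trimethoxybenzene | COc1ccc(OC)c(OC)c1C(C)C | intermediate
6 | acetyl chloride | CC(=O)Cl | starting material
7 | 1-[2,4,5-trimethoxy-3-(propan-2-yl)phenyl]ethan-1-one | CC(=O)c1cc(OC)c(OC)c(C(C)C)c1OC | intermediate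
8 | dibenzyl carbonate | O=C(OCc1ccccc1)OCc1ccccc1 | starting material
9 | benzyl 3-oxo-3-[2,4,5-trimethoxy-3-(propan-2-yl)phenyl]propanoate | O=C(CC(=O)OCc1ccccc1)c1cc(OC)c(OC)c(C(C)C)c1OC | intermediate
10 | methyl 4-oxobutanoate | COC(=O)CCC=O | starting material
11 | 1-benzyl 6-methyl 2-[2,4,5-trimethoxy-3-(propan-2-yl)benzoyl]hex-2-enedioate (E/Z mixture) | COC(=O)CCC=C(C(=O)OCc1ccccc1)C(=O)c1cc(OC)c(OC)c(C(C)C)c1OC | intermediate
12 | racemic trans-benzyl 4,5,7-trimethoxy-3-(3-methoxy-3-oxopropyl)-1-oxo-6-(propan-2-yl)indane-2-carboxylate | COC(=O)CCC1C(C(=O)OCc2ccccc2)C(=O)c2c(OC)c(C(C)C)c(OC)c(OC)c12 | intermediate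
13 | C2 phenylselenide of 12 (racemic) | COC(=O)CCC1C([Se]c2ccccc2)(C(=O)OCc2ccccc2)C(=O)c2c(OC)c(C(C)C)c(OC)c(OC)c12 | intermediate (not isolated)
14 | C2 selenoxide of 12 (racemic) | COC(=O)CCC1C([Se](=O)c2ccccc2)(C(=O)OCc2ccccc2)C(=O)c2c(OC)c(C(C)C)c(OC)c(OC)c12 | intermediate (not isolated)
15 | benzyl 4,5,7-trimethoxy-3-(3-methoxy-3-oxopropyl)-1-oxo-6-(propan-2-yl)-1H-indene-2-carboxylate | COC(=O)CCC1=C(C(=O)OCc2ccccc2)C(=O)c2c(OC)c(C(C)C)c(OC)c(OC)c12 | intermediate
16 | benzyl (3R)-4,5,7-trimethoxy-3-(3-methoxy-3-oxopropyl)-3-methyl-1-oxo-6-(propan-2-yl)indane-2-carboxylate (C2 epimers plus enol) | O=C(OCc1ccccc1)C1C(=O)c2c(OC)c(C(C)C)c(OC)c(OC)c2[C@]1(C)CCC(=O)OC | intermediate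
17 | dibromomethane | BrCBr | starting material
18 | benzyl (3S)-2-(bromomethyl)-4,5,7-trimethoxy-3-(3-methoxy-3-oxopropyl)-3-methyl-1-oxo-6-(propan-2-yl)indane-2-carboxylate (both C2 epimers) | O=C(OCc1ccccc1)C1(CBr)C(=O)c2c(OC)c(C(C)C)c(OC)c(OC)c2[C@]1(C)CCC(=O)OC | intermediate
19 | benzyl (3R,4R)-5,6,8-trimethoxy-4-(3-methoxy-3-oxopropyl)-4-methyl-1-oxo-7-(propan-2-yl)-1,2,3,4-tetrahydronaphthalene-3-carboxylate | O=C(OCc1ccccc1)[C@@H]1CC(=O)c2c(OC)c(C(C)C)c(OC)c(OC)c2[C@]1(C)CCC(=O)OC | intermediate
20 | (3R,4R)-5,6,8-trimethoxy-4-(3-methoxy-3-oxopropyl)-4-methyl-1-oxo-7-(propan-2-yl)-1,2,3,4-tetrahydronaphthalene-3-carboxylic acid | O=C(O)[C@@H]1CC(=O)c2c(OC)c(C(C)C)c(OC)c(OC)c2[C@]1(C)CCC(=O)OC | intermediate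
21 | acid chloride of 20 | O=C(Cl)[C@@H]1CC(=O)c2c(OC)c(C(C)C)c(OC)c(OC)c2[C@]1(C)CCC(=O)OC | intermediate (not isolated)
22 | methyl 3-[(3R,4R)-3-acetyl-5,6,8-trimethoxy-4-methyl-1-oxo-7-(propan-2-yl)-1,2,3,4-tetrahydronaphthalen-4-yl]propanoate | CC(=O)[C@@H]1CC(=O)c2c(OC)c(C(C)C)c(OC)c(OC)c2[C@]1(C)CCC(=O)OC | intermediate
23 | methyl 3-[(3S,4R)-5,6,8-trimethoxy-4-methyl-1-oxo-7-(propan-2-yl)-3-(prop-1-en-2-yl)-1,2,3,4-tetrahydronaphthalen-4-yl]propanoate | C=C(C)[C@@H]1CC(=O)c2c(OC)c(C(C)C)c(OC)c(OC)c2[C@]1(C)CCC(=O)OC | intermediate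
24 | 3-[(3S,4R)-5,6,8-trimethoxy-4-methyl-1-oxo-7-(propan-2-yl)-3-(prop-1-en-2-yl)-1,2,3,4-tetrahydronaphthalen-4-yl]propanoic acid | C=C(C)[C@@H]1CC(=O)c2c(OC)c(C(C)C)c(OC)c(OC)c2[C@]1(C)CCC(=O)O | intermediate
25 | 3-[(3S,4R)-6-methoxy-4-methyl-1,5,8-trioxo-7-(propan-2-yl)-3-(prop-1-en-2-yl)-1,2,3,4,5,8-hexahydronaphthalen-4-yl]propanoic acid | C=C(C)[C@@H]1CC(=O)C2=C(C(=O)C(OC)=C(C(C)C)C2=O)[C@]1(C)CCC(=O)O | intermediate
26 | 3-[(3S,4R)-6-hydroxy-4-methyl-1,5,8-trioxo-7-(propan-2-yl)-3-(prop-1-en-2-yl)-1,2,3,4,5,8-hexahydronaphthalen-4-yl]propanoic acid | C=C(C)[C@@H]1CC(=O)C2=C(C(=O)C(O)=C(C(C)C)C2=O)[C@]1(C)CCC(=O)O | intermediate (not isolated)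
27 | 3-[(3S,4R)-5,6,8-trihydroxy-4-methyl-1-oxo-7-(propan-2-yl)-3-(prop-1-en-2-yl)-1,2,3,4-tetrahydronaphthalen-4-yl]propanoic acid | C=C(C)[C@@H]1CC(=O)c2c(O)c(C(C)C)c(O)c(O)c2[C@]1(C)CCC(=O)O | target

**Totals**
Total step count: 16. Longest linear sequence: 16 steps (from 1).

**Steps most likely to fail**

Step 8. The methyl transfer may show poor enantiofacial discrimination, or stall at the β-carbon crowded by the neighbouring methoxy group. The fallback sets out from 15: uncatalysed addition of Me2CuLi (THF, −78 °C) should give the racemic keto diester F1. Preparative chromatography on a chiral stationary phase then separates 16 from the unwanted (3S)-enantiomer F2. The route is rejoined at 16, so absolute control moves from catalysis to resolution.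

Step 10. The primary radical may be reduced before it adds to the carbonyl, may shift a hydrogen from the CH2 next to the chain ester, or the final quench may show a weak facial bias. The fallback sets out from 16 and bypasses 18: zinc-carbenoid chain extension of the β-keto ester (Et2Zn, CH2I2, CH2Cl2, 0 °C → rt). The zinc enolate is cyclopropanated and the cyclopropoxide fragments to the ring-expanded organozinc intermediate F3. This is protonated at C3 with a hindered proton source under kinetic control, on the face away from the propanoate arm. The same C1–C2 bond is made by a closed-shell path with no radical side reactions, and the route is rejoined at 19.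

Step 9. The hindered enolate may alkylate on oxygen, or C-alkylation next to the quaternary carbon may be too slow and give decomposition on forcing. The fallback sets out from 16: aldol reaction with aqueous formaldehyde (KHCO3 cat., THF, rt) should give the hydroxymethyl keto diester F4. An Appel reaction (CBr4, PPh3, CH2Cl2, 0 °C → reflux) then converts F4 into 18, where the route is rejoined.

**Further compounds**
F1 | step 8 | racemic benzyl 4,5,7-trimethoxy-3-(3-methoxy-3-oxopropyl)-3-methyl-1-oxo-6-(propan-2-yl)indane-2-carboxylate | O=C(OCc1ccccc1)C1C(=O)c2c(OC)c(C(C)C)c(OC)c(OC)c2C1(C)CCC(=O)OC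
F2 | step 8 | benzyl (3S)-4,5,7-trimethoxy-3-(3-methoxy-3-oxopropyl)-3-methyl-1-oxo-6-(propan-2-yl)indane-2-carboxylate (enantiomer of 16) | O=C(OCc1ccccc1)C1C(=O)c2c(OC)c(C(C)C)c(OC)c(OC)c2[C@@]1(C)CCC(=O)OC
F3 | step 10 | ring-expanded C3 organozinc intermediate (drawn as the ethylzinc species) | CC[Zn]C1(C(=O)OCc2ccccc2)CC(=O)c2c(OC)c(C(C)C)c(OC)c(OC)c2[C@]1(C)CCC(=O)OC
F4 | step 9 | benzyl (3S)-2-(hydroxymethyl)-4,5,7-trimethoxy-3-(3-methoxy-3-oxopropyl)-3-methyl-1-oxo-6-(propan-2-yl)indane-2-carboxylate (C2 epimers) | O=C(OCc1ccccc1)C1(CO)C(=O)c2c(OC)c(C(C)C)c(OC)c(OC)c2[C@]1(C)CCC(=O)OC
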